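**Retrosynthetic overview**
1. Target 10 ⇐ quinolone methyl ester 8 by double MeMgBr addition; the tertiary carbinol is made last so it never meets the hot cyclisation.
2. 8 ⇐ β-anilino acrylate 7 by Conrad–Limpach thermal cyclisation; this is the only ring-forming step (pyridone ring closed onto the benzene ring of aniline).
3. 7 ⇐ α-methoxy-β-keto ester 5 + aniline 6 (enamine condensation).
4. 5 ⇐ key C–C bond (future C2–C3 of the quinolone): intermolecular crossed Claisen condensation of the lithium enolate 4 of methyl methoxyacetate 3 with acid chloride 2.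
5. 2 ⇐ commercial monomethyl dodecanedioate 1.

Assumption: the target has no stereocentre and is achiral, so there is no enantiomer to control; the double-bond geometries drawn for 4 and 7 are the chelated/hydrogen-bonded forms and have no consequence for the route.

**Step 1**
Reactants: 1 12-methoxy-12-oxododecanoic acid (monomethyl dodecanedioate)
Product: 2 methyl 12-chloro-12-oxododecanoate
Conditions: (COCl)2 (1.3 equiv), DMF (cat.), CH2Cl2, 0 °C → rt, 2 h; evaporate, co-evaporate with toluene, use crude
Reagents that add atoms: oxalyl chloride, ClC(=O)C(=O)Cl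
Why: DMF-catalysed (Vilsmeier-type) acid chloride formation converts only the free acid, leaves the methyl ester untouched and gives only gaseous by-products.

**Step 2**
Reactants: 2 methyl 12-chloro-12-oxododecanoate; 3 methyl methoxyacetate (2.2 equiv)
Product: 5 dimethyl 2-methoxy-3-oxotetradecanedioate, via lithium enolate of methyl methoxyacetate 4 (not isolated)
Conditions: 3, LiN(i-Pr)2 (2.1 equiv), THF, −78 °C, 45 min; then 2 (1.0 equiv) in THF, −78 °C, 1 h; sat. aq. NH4Cl
Reagents that add atoms: none
Why: Crossed Claisen condensation (C-acylation of a preformed lithium ester enolate): at −78 °C the acid chloride is far more electrophilic than the remote methyl ester, and the second equivalent of enolate deprotonates the acidic product so it is not acylated again; the new C2 centre is racemic and is erased in step 3.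

**Step 3**
Reactants: 5 dimethyl 2-methoxy-3-oxotetradecanedioate; 6 aniline (1.1 equiv)
Product: 7 dimethyl (2E)-3-anilino-2-methoxytetradec-2-enedioate
Conditions: p-TsOH·H2O (5 mol %), cyclohexane, reflux, Dean–Stark, 16–24 h
Reagents that add atoms: none
Why: Acid-catalysed enamine condensation (first stage of the Conrad–Limpach synthesis) occurs at the ketone, the most electrophilic carbonyl, and azeotropic water removal drives it to the N–H···O=C hydrogen-bonded β-enamino ester; at 81 °C neither ester forms an anilide.

**Step 4**
Reactants: 7 dimethyl (2E)-3-anilino-2-methoxytetradec-2-enedioate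
Product: 8 methyl 11-(3-methoxy-4-oxo-1,4-dihydroquinolin-2-yl)undecanoate
Conditions: add 7 dropwise to Ph2O at 250 °C, 20 min; cool, dilute with hexanes, filter
Reagents that add atoms: none
Why: Conrad–Limpach thermal cyclisation: loss of methanol from the conjugated ester gives an imino-ketene that closes by 6π-electrocyclisation onto the aniline ring and tautomerises to the 4-quinolone; the remote saturated ester cannot take part.

**Step 5**
Reactants: 8 methyl 11-(3-methoxy-4-oxo-1,4-dihydroquinolin-2-yl)undecanoate
Product: 10 2-(11-hydroxy-11-methyldodecyl)-3-methoxyquinolin-4(1H)-one, via methyl ketone 9 (not isolated)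
Conditions: MeMgBr (3.0 M in Et2O, 6 equiv), THF, 0 °C → rt, 3 h; sat. aq. NH4Cl
Reagents that add atoms: methylmagnesium bromide, C[Mg]Br
Why: Grignard double addition to an ester: the first equivalent deprotonates N–H to an unreactive magnesium quinolonate, and ketone 9 is more electrophilic than the ester so it is consumed as it forms to give the tertiary alcohol.

**Compound list**
1 | 12-methoxy-12-oxododecanoic acid (monomethyl dodecanedioate) | COC(=O)CCCCCCCCCCC(=O)O | starting material
2 | methyl 12-chloro-12-oxododecanoate | COC(=O)CCCCCCCCCCC(=O)Cl | intermediate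
3 | methyl methoxyacetate | COCC(=O)OC | starting material
4 | lithium enolate of methyl methoxyacetate (lithium 1,2-dimethoxyethenolate, chelated geometry) | [Li+].[O-]/C(OC)=C\OC | intermediate
5 | dimethyl 2-methoxy-3-oxotetradecanedioate (racemic at C2) | COC(=O)C(OC)C(=O)CCCCCCCCCCC(=O)OC | intermediate
6 | aniline | Nc1ccccc1 | starting material
7 | dimethyl (2E)-3-anilino-2-methoxytetradec-2-enedioate (NH cis to the conjugated ester) | COC(=O)/C(OC)=C(\Nc1ccccc1)CCCCCCCCCCC(=O)OC | intermediate
8 | methyl 11-(3-methoxy-4-oxo-1,4-dihydroquinolin-2-yl)undecanoate | COC(=O)CCCCCCCCCCc1[nH]c2ccccc2c(=O)c1OC | intermediate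
9 | 3-methoxy-2-(11-oxododecyl)quinolin-4(1H)-one (present in the flask as its N-magnesium salt, drawn neutral) | CC(=O)CCCCCCCCCCc1[nH]c2ccccc2c(=O)c1OC | intermediate
10 | 2-(11-hydroxy-11-methyldodecyl)-3-methoxyquinolin-4(1H)-one | COc1c(CCCCCCCCCCC(C)(C)O)[nH]c2ccccc2c1=O | target

**Totals**
Total step count: 5. Longest linear sequence: 5 steps (1 → 2 → 5 → 7 → 8 → 10).

**Steps most likely to fail, with fallbacks**

Step 2 (crossed Claisen). The α-alkoxy ester enolate is fragile, and O-acylation or double acylation may lower the yield. The fallback sets out from 2 and comes back at 5. Reduce 2 with LiAlH(Ot-Bu)3 in THF at −78 °C to methyl 12-oxododecanoate F1. Add enolate 4 (from 3 and LiN(i-Pr)2, THF, −78 °C) in an intermolecular aldol addition to give dimethyl 3-hydroxy-2-methoxytetradecanedioate F2 as a diastereomer mixture, which does not matter. Oxidise the secondary alcohol with Dess–Martin periodinane (NaHCO3, CH2Cl2, rt) to reach 5.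

Step 3 (enamine condensation). The α-substituted keto ester may condense slowly or incompletely. The fallback sets out from 5 and comes back at 7. Convert 5 with Tf2O and i-Pr2NEt in CH2Cl2 at −78 → 0 °C into the enol triflate dimethyl (2E)-2-methoxy-3-{[(trifluoromethyl)sulfonyl]oxy}tetradec-2-enedioate F3 (either geometry serves). Couple F3 with aniline 6 by C–N cross-coupling using Pd(OAc)2, Xantphos and Cs2CO3 in toluene at 80 °C to give 7 without any equilibrium condensation.

Step 4 (250 °C cyclisation). Charring or incomplete ring closure is possible. The fallback sets out from 2 and comes back at 8 through a Camps cyclisation that closes the ring below 100 °C.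
- ortho-Lithiate tert-butyl phenylcarbamate with t-BuLi (2.2 equiv, THF, −78 → −20 °C) and acylate with N,2-dimethoxy-N-methylacetamide to give tert-butyl [2-(methoxyacetyl)phenyl]carbamate F4.
- Remove the carbamate with CF3CO2H in CH2Cl2 to give 1-(2-aminophenyl)-2-methoxyethan-1-one F5.
- Acylate F5 with 2 (pyridine, CH2Cl2, 0 °C) to give methyl 12-{[2-(methoxyacetyl)phenyl]amino}-12-oxododecanoate F6.
- Treat F6 with NaOMe in MeOH at reflux: the more acidic α-methoxy ketone enolate adds to the amide carbonyl and dehydrates to 8. Methoxide can only exchange the remote methyl ester with itself.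

**Further compounds**
F1 | step 2 | methyl 12-oxododecanoate | COC(=O)CCCCCCCCCCC=O
F2 | step 2 | dimethyl 3-hydroxy-2-methoxytetradecanedioate (diastereomer mixture, racemic) | COC(=O)C(OC)C(O)CCCCCCCCCCC(=O)OC
F3 | step 3 | dimethyl (2E)-2-methoxy-3-{[(trifluoromethyl)sulfonyl]oxy}tetradec-2-enedioate | COC(=O)/C(OC)=C(\OS(=O)(=O)C(F)(F)F)CCCCCCCCCCC(=O)OC
F4 | step 4 | tert-butyl [2-(methoxyacetyl)phenyl]carbamate | COCC(=O)c1ccccc1NC(=O)OC(C)(C)C
F5 | step 4 | 1-(2-aminophenyl)-2-methoxyethan-1-one | COCC(=O)c1ccccc1N
F6 | step 4 | methyl 12-{[2-(methoxyacetyl)phenyl]amino}-12-oxododecanoate | COCC(=O)c1ccccc1NC(=O)CCCCCCCCCCC(=O)OC
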